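Readings and results come from a simulation with constants of no real substance; scatter was added.

The ratio I looked for compares the lifetime of J with the time constant at which fresh J takes G down. With dissolved L frozen at 14 mM, G falls pseudo-first-order, with a rate constant proportional to c_J. If c_J decays exponentially, the logarithm of charged c_G over final c_G equals that ratio. G in the epsilon run read 32.6% at 900 min, which gives 1.12, the catalyst budget N.

all flasks: G 0.050 M; L 14 mM (held)
- epsilon: J 0.5 mol%; temperature 25 °C; the very flask that is asked about, followed so far
- eta: J 1 mol%; temperature 20 °C; run made earlier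
- flask: J 0.5 mol%; temperature 25 °C; time 25 h

- epsilon (time / min: X / %, G / %): 80.0: 31.3, 69.3; 120: 40.9, 58.4; 180: 52.4, 48.2; 240: 57.0, 42.6; 360: 64.1, 37.1; 600: 68.7, 32.9; 900: 69.1, 32.6
- eta (time / min: X / %, G / %): 2.50: 0.5, 100.3; 4.00: 1.4, 99.2; 6.00: 2.7, 99.9; 10.0: 5.0, 95.6; 15.0: 9.8, 91.2; 20.0: 11.3, 89.2; 30.0: 19.9, 79.6

(scatter of a reading: 1 percentage point)

- what is taken out of X is counted as made
- at the start none of L is in solution
- additions bring no volume worth counting

- ash: at 25 h add J, 100% of the amount charged, then wait 12 h
- larch: at 25 h raise the temperature by 20 K, then wait 12 h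
- elm: change nothing and wait 12 h more
- cedar: at 25 h take out 90% of the X then present, then wait 12 h

1. X, in percent of the G first charged, at 25 h
2. the option that brings most further X ("none" if no option brings more than 2 percentage points) (ash / larch / elm / cedar / none)
3. X present, with what was taken out counted in, in percent of the G first charged, after ash
4. X present, with what was taken out counted in, in percent of the G first charged, after elm

I tested the single number by asking what decay constant each reading demands, given N. The reading at 80.0 min gives 0.00495 min⁻¹, and the one at 360 min gives 0.00600 min⁻¹, which is larger. So the frozen form was approximate. N also did not separate dead J from an equilibrium: either reading gives a plateau of G. I chose dead J as a judgement.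

On that reading, 25 h lies far beyond the lifetime of J, so I put X at about the plateau, 69.1%, and elm gains nothing. Ash spends the budget again on the remaining G, and 12 h outlasts that lifetime, so I expected 89.4% and named ash best.

The forecast differed. It gave 68.5% for now, 68.5% after elm and 68.7% after ash, and it named cedar best: “Extra J and waiting therefore gain nothing.”

The flask gave 68.4% at 25 h, 68.4% after elm and 96.0% after ash, so ash was best, and J stood at 0% of its charge at 1500 min.

    L ⇌ E, rate k1*(csat - [E]) (kL = 12.0 h⁻¹)
    J → D (k = 0.410 h⁻¹, Ea = 105 kJ mol⁻¹)
    2 E → Q (k = 12.0 M⁻¹ h⁻¹, Ea = 48.0 kJ mol⁻¹)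
    G + E + J → X + J, rate k4*[G]*[E]*[J]/(1 + ([G]/sat4)) (26.0 mM, k = 3.20 × 10⁵ M⁻² h⁻¹, Ea = 40.0 kJ mol⁻¹)
    (constants at 25 °C)

Reckoned from the flask's own numbers, the second dose was worth 2.06, more than N. A neighbour flask with 0.030 M of G at the same mol% of J has less J charged, so I scaled N to 0.673, which gives 49.0% of X, less than the 57.3% that flask gave.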